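Ring A is disconnected across C3–C4 and C5–C10 (abietane numbering), as the [4+2] adduct of a C10=C1–C2=C3 diene and the C4=C5 bond of a (Z)-2-methylenoate. Both halves hang on adjacent carbons C8 and C9 of aromatic ring C, so one intramolecular Diels–Alder reaction closes rings A and B and sets C4, C5 and C10. The cis-1,3-diaxial C20 oxygen and C19 carboxyl of the δ-lactone are exploited as a magnesium alkoxide–ester bridge that steers the exo, trans-fused transition state and then lactonises in the same flask. A temporary C7 silyloxy stereocentre, later the C7 ketone, relays absolute configuration. The precursor is an acyclic triene: aryl (Z)-dienol plus (Z)-enoate.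

Key step: step 13

Remarks: Abietane numbering is used for all compounds (ring A: C1–C5 and C10; ring B: C5–C10; aromatic ring C: C8, C9, C11–C14; C18 methyl and C19 carboxyl carbon on C4; C20 is the CH2O carbon on C10). Assumption: ethyl 2-[bis(2,2,2-trifluoroethoxy)phosphoryl]propanoate, (+)-B-methoxydiisopinocampheylborane and 4-bromofuran-2(5H)-one are taken as commercially available.

**Step 1**
Reactants: 1 1,2,4-trimethoxybenzene
Product: 3 2-(2,3,6-trimethoxyphenyl)propan-2-ol, via 2,3,6-trimethoxyphenyllithium 2 (not isolated)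
Conditions: n-BuLi, TMEDA, THF, 0 °C; acetone, −78 °C → rt; H2O
Reagents that add atoms: acetone, CC(C)=O
Why: Directed ortho-metalation removes the C–H flanked by two methoxy groups, and the aryllithium should add 1,2 to acetone.

**Step 2**
Reactants: 3 2-(2,3,6-trimethoxyphenyl)propan-2-ol
Product: 4 1,2,4-trimethoxy-3-(propan-2-yl)benzene
Conditions: Et3SiH, CF3CO2H, CH2Cl2, 0 °C → rt
Reagents that add atoms: none
Why: Ionic hydrogenation, in which the acid ionises the tertiary benzylic alcohol to a cation stabilised by two ortho oxygens and the silane delivers hydride.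

**Step 3**
Reactants: 4 1,2,4-trimethoxy-3-(propan-2-yl)benzene
Product: 5 2,4,5-trimethoxy-3-(propan-2-yl)benzaldehyde
Conditions: Cl2CHOMe, TiCl4, CH2Cl2, −20 → 0 °C; H2O
Reagents that add atoms: dichloromethyl methyl ether, COC(Cl)Cl; water, O
Why: Rieche formylation (Friedel–Crafts type) should attack the one free position that is ortho to one methoxy group and para to another, which is the future C8.

**Step 4**
Reactants: 5 2,4,5-trimethoxy-3-(propan-2-yl)benzaldehyde
Product: 6 2-bromo-3,4,6-trimethoxy-5-(propan-2-yl)benzaldehyde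
Conditions: N-bromosuccinimide, MeCN, rt, dark
Reagents that add atoms: N-bromosuccinimide, O=C1CCC(=O)N1Br
Why: Electrophilic aromatic bromination can only occur at the single remaining aromatic C–H (future C9), which is activated by its ortho methoxy group.

**Step 5**
Reactants: 6 2-bromo-3,4,6-trimethoxy-5-(propan-2-yl)benzaldehyde
Product: 7 (1R)-1-[2-bromo-3,4,6-trimethoxy-5-(propan-2-yl)phenyl]but-3-en-1-ol
Conditions: allylMgBr, (+)-Ipc2BOMe, Et2O, −78 °C → rt; then 6, −78 °C; NaOH, H2O2
Reagents that add atoms: allylmagnesium bromide, C=CC[Mg]Br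
Why: Brown asymmetric allylboration through a chair six-membered transition state, in which the reagent derived from (−)-α-pinene should deliver allyl to the Re face of the aldehyde and set (R)-C7.

**Step 6**
Reactants: 7 (1R)-1-[2-bromo-3,4,6-trimethoxy-5-(propan-2-yl)phenyl]but-3-en-1-ol
Product: 8 tert-butyl{[(1R)-1-[2-bromo-3,4,6-trimethoxy-5-(propan-2-yl)phenyl]but-3-en-1-yl]oxy}dimethylsilane
Conditions: TBSOTf, 2,6-lutidine, CH2Cl2, −78 → 0 °C
Reagents that add atoms: tert-butyldimethylsilyl triflate, CC(C)(C)[Si](C)(C)OS(=O)(=O)C(F)(F)F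
Why: Silylation with the silyl triflate is reactive enough for the hindered secondary benzylic alcohol and blocks later lactonisation onto the enoate.

**Step 7**
Reactants: 8 tert-butyl{[(1R)-1-[2-bromo-3,4,6-trimethoxy-5-(propan-2-yl)phenyl]but-3-en-1-yl]oxy}dimethylsilane
Product: 9 (3R)-3-[2-bromo-3,4,6-trimethoxy-5-(propan-2-yl)phenyl]-3-[(tert-butyldimethylsilyl)oxy]propanal
Conditions: OsO4 (2 mol%), NaIO4, 2,6-lutidine, 1,4-dioxane/H2O, rt
Reagents that add atoms: sodium periodate, [Na+].[O-]I(=O)(=O)=O (terminal oxidant; the oxygen is passed on through OsO4, O=[Os](=O)(=O)=O)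
Why: Lemieux–Johnson cleavage (catalytic dihydroxylation, then periodate glycol cleavage) of the only alkene, with lutidine buffering against β-elimination of the silyloxy group.

**Step 8**
Reactants: 9 (3R)-3-[2-bromo-3,4,6-trimethoxy-5-(propan-2-yl)phenyl]-3-[(tert-butyldimethylsilyl)oxy]propanal
Product: 10 ethyl (2Z,5R)-5-[2-bromo-3,4,6-trimethoxy-5-(propan-2-yl)phenyl]-5-[(tert-butyldimethylsilyl)oxy]-2-methylpent-2-enoate
Conditions: ethyl 2-[bis(2,2,2-trifluoroethoxy)phosphoryl]propanoate, KN(SiMe3)2, 18-crown-6, THF, −78 °C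
Reagents that add atoms: ethyl 2-[bis(2,2,2-trifluoroethoxy)phosphoryl]propanoate, CCOC(=O)C(C)P(=O)(OCC(F)(F)F)OCC(F)(F)F
Why: Still–Gennari olefination, in which the electron-poor phosphonate makes collapse of the kinetic adduct fast and should give the (Z)-trisubstituted enoate with C6 cis to the ester.

**Step 9**
Reactants: 11 4-bromofuran-2(5H)-one
Product: 12 4-(4,4,5,5-tetramethyl-1,3,2-dioxaborolan-2-yl)furan-2(5H)-one
Conditions: B2pin2, PdCl2(PPh3)2 (3 mol%), PPh3, KOPh, toluene, 50 °C
Reagents that add atoms: bis(pinacolato)diboron, CC1(C)OB(OC1(C)C)B1OC(C)(C)C(C)(C)O1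
Why: Miyaura borylation of an alkenyl bromide (oxidative addition, phenoxide-assisted transmetalation with the diboron, reductive elimination).

**Step 10**
Reactants: 12 4-(4,4,5,5-tetramethyl-1,3,2-dioxaborolan-2-yl)furan-2(5H)-one
Product: 13 4-(4,4,5,5-tetramethyl-1,3,2-dioxaborolan-2-yl)-2,5-dihydrofuran-2-ol (racemic lactol)
Conditions: iBu2AlH (1.1 equiv), CH2Cl2, −78 °C; aq. potassium sodium tartrate
Reagents that add atoms: none
Why: Partial reduction of the lactone stops at the lactol because the aluminium hemiacetal is stable at low temperature until work-up.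

**Step 11**
Reactants: 13 4-(4,4,5,5-tetramethyl-1,3,2-dioxaborolan-2-yl)-2,5-dihydrofuran-2-ol
Product: 14 (2Z)-2-(4,4,5,5-tetramethyl-1,3,2-dioxaborolan-2-yl)penta-2,4-dien-1-ol
Conditions: Ph3PCH3Br, KOtBu, THF, 0 °C → rt
Reagents that add atoms: methyltriphenylphosphonium bromide, C[P+](c1ccccc1)(c1ccccc1)c1ccccc1.[Br-]
Why: Wittig methylenation of the ring-opened hydroxy-enal form of the lactol keeps the geometry of the former ring double bond, so CH2OH ends cis to the new vinyl group.

**Step 12**
Reactants: 10 ethyl (2Z,5R)-5-[2-bromo-3,4,6-trimethoxy-5-(propan-2-yl)phenyl]-5-[(tert-butyldimethylsilyl)oxy]-2-methylpent-2-enoate; 14 (2Z)-2-(4,4,5,5-tetramethyl-1,3,2-dioxaborolan-2-yl)penta-2,4-dien-1-ol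
Product: 15 ethyl (2Z,5R)-5-[(tert-butyldimethylsilyl)oxy]-5-{2-[(2Z)-1-hydroxypenta-2,4-dien-2-yl]-3,4,6-trimethoxy-5-(propan-2-yl)phenyl}-2-methylpent-2-enoate
Conditions: Pd(OAc)2 (5 mol%), SPhos (10 mol%), K3PO4, THF/H2O, 50 °C
Reagents that add atoms: none
Why: Suzuki–Miyaura coupling proceeds with retention of alkene geometry, and the bulky electron-rich biarylphosphine should allow oxidative addition at the di-ortho-substituted aryl bromide at a temperature the triene tolerates.

**Step 13**
Reactants: 15 ethyl (2Z,5R)-5-[(tert-butyldimethylsilyl)oxy]-5-{2-[(2Z)-1-hydroxypenta-2,4-dien-2-yl]-3,4,6-trimethoxy-5-(propan-2-yl)phenyl}-2-methylpent-2-enoate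
Product: 18 7α-[(tert-butyldimethylsilyl)oxy]-11,12,14-trimethoxyabieta-1,8,11,13-tetraen-19,20-olide (7R; 5α-H; 4α-methyl; C19 and C20 both β), via bromomagnesium alkoxide of the triene 16 (not isolated), via cycloadduct bromomagnesium alkoxide 17 (not isolated)
Conditions: MeMgBr (1.05 equiv), toluene (0.005 M), 0 °C, then 80 °C; aq. NH4Cl
Reagents that add atoms: none
Why: MeMgBr turns the C20 hydroxyl into a bromomagnesium alkoxide whose divalent magnesium binds the C19 ester carbonyl, which activates the enoate and holds it exo beneath the s-cis diene; a concerted, asynchronous [4+2] cycloaddition then forms C5–C10 and C3–C4, and the alkoxide attacks the now 1,3-diaxial ester to give the δ-lactone. The closest known reaction type is the type 1 intramolecular Diels–Alder reaction of a 1,7,9-decatrienoate, run on a metal-alkoxide template of the kind that links a dienol to an acrylate ester. Ring A closes as the cyclohexene of the cycloaddition itself, ring B closes as the six-membered tether ring through the anti (trans-fused) transition state, and the lactone ring closes by 6-exo-trig transesterification with loss of ethoxide. The C4/C5 relationship follows from suprafacial addition to the (Z)-enoate (C6 and C19 cis); C10 relative to C5 follows from the (Z)-dienol geometry (aryl outside, CH2O inside) together with the exo ester orientation fixed by the magnesium bridge; the absolute sense follows from the (7R)-silyloxy group, which should sit pseudo-axial to avoid peri strain with the C14 methoxy group. The step needs anti over syn (trans over cis ring fusion) and π-facial selectivity, secured by the bridge and by the C7 stereocentre respectively, while high dilution suppresses intermolecular transesterification and the moderate temperature disfavours the [1,5]-hydrogen shift open to (Z)-dienols.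

**Step 14**
Reactants: 18 7α-[(tert-butyldimethylsilyl)oxy]-11,12,14-trimethoxyabieta-1,8,11,13-tetraen-19,20-olide
Product: 19 7α-hydroxy-11,12,14-trimethoxyabieta-1,8,11,13-tetraen-19,20-olide
Conditions: Bu4NF, THF, 0 °C → rt
Reagents that add atoms: none
Why: Fluoride cleaves the Si–O bond (desilylation) and leaves the bridged lactone and the alkene untouched.

**Step 15**
Reactants: 19 7α-hydroxy-11,12,14-trimethoxyabieta-1,8,11,13-tetraen-19,20-olide
Product: 20 11,12,14-trimethoxy-7-oxoabieta-1,8,11,13-tetraen-19,20-olide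
Conditions: Dess–Martin periodinane, NaHCO3, CH2Cl2, rt
Reagents that add atoms: none
Why: Dess–Martin oxidation of the secondary benzylic alcohol gives the aryl ketone and removes the temporary C7 stereocentre once it has done its work.

**Step 16**
Reactants: 20 11,12,14-trimethoxy-7-oxoabieta-1,8,11,13-tetraen-19,20-olide
Product: 21 12-methoxy-7,11,14-trioxoabieta-1,8,12-trien-19,20-olide
Conditions: (NH4)2Ce(NO3)6 (2.5 equiv), MeCN/H2O, 0 °C
Reagents that add atoms: water, O
Why: Oxidative demethylation by tetravalent cerium converts the para-related C11/C14 methoxy pair into the para-quinone through two one-electron oxidations and attack of water, while the C12 methoxy group should survive as the vinylogous ester.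

**Step 17**
Reactants: 21 12-methoxy-7,11,14-trioxoabieta-1,8,12-trien-19,20-olide
Product: 22 (4S,5R,10R)-11,14-dihydroxy-12-methoxy-7-oxoabieta-8,11,13-trien-19,20-olide (CNP0159814.2)
Conditions: H2 (1 atm), Pd/C (10%), EtOAc, rt; filtration and concentration under argon
Reagents that add atoms: none
Why: Heterogeneous hydrogenation should saturate the cis-disubstituted C1=C2 bond and reduce the quinone to the hydroquinone in one operation; no stereocentre is created, and the hydrogen-bonded C7 aryl ketone is expected to resist reduction.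

**Compound list**

1 | 1,2,4-trimethoxybenzene | COc1ccc(OC)c(OC)c1 | starting material
2 | 2,3,6-trimethoxyphenyllithium | COc1ccc(OC)c([Li])c1OC | intermediate
3 | 2-(2,3,6-trimethoxyphenyl)propan-2-ol | COc1ccc(OC)c(C(C)(C)O)c1OC | intermediate
4 | 1,2,4-trimethoxy-3-(propan-2-yl)benzene | COc1ccc(OC)c(C(C)C)c1OC | intermediate
5 | 2,4,5-trimethoxy-3-(propan-2-yl)benzaldehyde | COc1cc(C=O)c(OC)c(C(C)C)c1OC | intermediate
6 | 2-bromo-3,4,6-trimethoxy-5-(propan-2-yl)benzaldehyde | COc1c(Br)c(C=O)c(OC)c(C(C)C)c1OC | intermediate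
7 | (1R)-1-[2-bromo-3,4,6-trimethoxy-5-(propan-2-yl)phenyl]but-3-en-1-ol | COc1c(OC)c(Br)c(c(OC)c1C(C)C)[C@H](O)CC=C | intermediate
8 | tert-butyl{[(1R)-1-[2-bromo-3,4,6-trimethoxy-5-(propan-2-yl)phenyl]but-3-en-1-yl]oxy}dimethylsilane | COc1c(OC)c(Br)c(c(OC)c1C(C)C)[C@H](O[Si](C)(C)C(C)(C)C)CC=C | intermediate
9 | (3R)-3-[2-bromo-3,4,6-trimethoxy-5-(propan-2-yl)phenyl]-3-[(tert-butyldimethylsilyl)oxy]propanal | COc1c(OC)c(Br)c(c(OC)c1C(C)C)[C@H](O[Si](C)(C)C(C)(C)C)CC=O | intermediate
10 | ethyl (2Z,5R)-5-[2-bromo-3,4,6-trimethoxy-5-(propan-2-yl)phenyl]-5-[(tert-butyldimethylsilyl)oxy]-2-methylpent-2-enoate | COc1c(OC)c(Br)c(c(OC)c1C(C)C)[C@H](O[Si](C)(C)C(C)(C)C)C/C=C(/C)C(=O)OCC | intermediate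
11 | 4-bromofuran-2(5H)-one | O=C1C=C(Br)CO1 | starting material
12 | 4-(4,4,5,5-tetramethyl-1,3,2-dioxaborolan-2-yl)furan-2(5H)-one | O=C1C=C(B2OC(C)(C)C(C)(C)O2)CO1 | intermediate
13 | 4-(4,4,5,5-tetramethyl-1,3,2-dioxaborolan-2-yl)-2,5-dihydrofuran-2-ol (racemic lactol) | OC1C=C(B2OC(C)(C)C(C)(C)O2)CO1 | intermediate
14 | (2Z)-2-(4,4,5,5-tetramethyl-1,3,2-dioxaborolan-2-yl)penta-2,4-dien-1-ol | OC/C(B1OC(C)(C)C(C)(C)O1)=C\C=C | intermediate
15 | ethyl (2Z,5R)-5-[(tert-butyldimethylsilyl)oxy]-5-{2-[(2Z)-1-hydroxypenta-2,4-dien-2-yl]-3,4,6-trimethoxy-5-(propan-2-yl)phenyl}-2-methylpent-2-enoate | COc1c(OC)c(/C(CO)=C/C=C)c(c(OC)c1C(C)C)[C@H](O[Si](C)(C)C(C)(C)C)C/C=C(/C)C(=O)OCC | intermediate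
16 | bromomagnesium alkoxide of triene 15 (C20–O–MgBr) | COc1c(OC)c(/C(CO[Mg]Br)=C/C=C)c(c(OC)c1C(C)C)[C@H](O[Si](C)(C)C(C)(C)C)C/C=C(/C)C(=O)OCC | intermediate
17 | cycloadduct bromomagnesium alkoxide (trans-fused A/B; ethyl ester on C4β, CH2OMgBr on C10β, 7α-silyloxy) | COc1c(OC)c2c(c(OC)c1C(C)C)[C@H](O[Si](C)(C)C(C)(C)C)C[C@@H]1[C@]2(CO[Mg]Br)C=CC[C@]1(C)C(=O)OCC | intermediate
18 | 7α-[(tert-butyldimethylsilyl)oxy]-11,12,14-trimethoxyabieta-1,8,11,13-tetraen-19,20-olide | COc1c(OC)c2c(c(OC)c1C(C)C)[C@H](O[Si](C)(C)C(C)(C)C)C[C@@H]1[C@]23C=CC[C@]1(C)C(=O)OC3 | intermediate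
19 | 7α-hydroxy-11,12,14-trimethoxyabieta-1,8,11,13-tetraen-19,20-olide | COc1c(OC)c2c(c(OC)c1C(C)C)[C@H](O)C[C@@H]1[C@]23C=CC[C@]1(C)C(=O)OC3 | intermediate
20 | 11,12,14-trimethoxy-7-oxoabieta-1,8,11,13-tetraen-19,20-olide | COc1c(OC)c2c(c(OC)c1C(C)C)C(=O)C[C@@H]1[C@]23C=CC[C@]1(C)C(=O)OC3 | intermediate
21 | 12-methoxy-7,11,14-trioxoabieta-1,8,12-trien-19,20-olide | COC=4C(=O)C2=C(C(=O)C=4C(C)C)C(=O)C[C@@H]1[C@]23C=CC[C@]1(C)C(=O)OC3 | intermediate
22 | (4S,5R,10R)-11,14-dihydroxy-12-methoxy-7-oxoabieta-8,11,13-trien-19,20-olide | COc1c(O)c2c(c(O)c1C(C)C)C(=O)C[C@@H]1[C@]23CCC[C@]1(C)C(=O)OC3 | target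

**Step count and risks**

Total step count: 17. Longest linear sequence: 14 steps (steps 1–8 and 12–17); steps 9–11 make the dienyl boronate.

Steps most likely to fail:

Step 13. The magnesium bridge may activate the hindered, trisubstituted enoate too weakly. The cycloaddition would then be slow, and the syn (cis-fused) pathway or a [1,5]-hydrogen shift of the (Z)-dienol would compete. The fallback makes the C20–O–C19 link covalent before the cycloaddition. Setting out from 15, saponification (LiOH, THF/H2O) would give the seco acid (2Z,5R)-5-silyloxy-5-aryl-2-methylpent-2-enoic acid F1. Yamaguchi macrolactonisation (2,4,6-trichlorobenzoyl chloride, Et3N, then DMAP, toluene, high dilution) would close the ten-membered lactone F2. In F2 the (Z)-enoate and the diene are held face to face, so a transannular Diels–Alder reaction on warming would form the same two bonds with the exo ester geometry enforced by the ring. This returns to the route at 18.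

Step 12. Oxidative addition at the electron-rich, di-ortho-substituted C–Br bond may be slow, so that protodeboronation or decomposition of the dienyl boronate wins. The fallback inverts the roles of the partners. Setting out from 10, Miyaura borylation (Pd2(dba)3, XPhos, B2pin2, KOAc, 1,4-dioxane) would give the aryl pinacol boronate F3. Separately, 11 would be reduced with iBu2AlH to 4-bromo-2,5-dihydrofuran-2-ol F4 and methylenated (Ph3PCH3Br, KOtBu) to (2E)-2-bromopenta-2,4-dien-1-ol F5. Suzuki–Miyaura coupling of F3 with F5 places the oxidative addition on the unhindered alkenyl bromide and returns to the route at 15.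

Step 16. The C7 ketone lowers the electron density of the ring, so oxidation may stall, or it may take the ortho-quinone course across the C11/C12 pair. The fallback separates demethylation from oxidation. Setting out from 20, BBr3 (CH2Cl2, −78 → 0 °C) would cleave all three methyl ethers to the 11,12,14-triol F6. Oxidation with air or Ag2O would give the 12-hydroxy-11,14-quinone F7. O-methylation of its single, acidic (vinylogous acid) hydroxyl with trimethylsilyldiazomethane in MeOH/toluene returns to the route at 21.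

**Further compounds**

F1 | step 13 | (2Z,5R)-5-[(tert-butyldimethylsilyl)oxy]-5-{2-[(2Z)-1-hydroxypenta-2,4-dien-2-yl]-3,4,6-trimethoxy-5-(propan-2-yl)phenyl}-2-methylpent-2-enoic acid | COc1c(OC)c(/C(CO)=C/C=C)c(c(OC)c1C(C)C)[C@H](O[Si](C)(C)C(C)(C)C)C/C=C(/C)C(=O)O
F2 | step 13 | ten-membered macrolactone of F1 (C20–O–C19 ester; exocyclic vinyl on C1; 7R) | COc1c(OC)c2c(c(OC)c1C(C)C)[C@H](O[Si](C)(C)C(C)(C)C)C/C=C(/C)C(=O)OC/C2=C\C=C
F3 | step 12 | ethyl (2Z,5R)-5-[(tert-butyldimethylsilyl)oxy]-2-methyl-5-[3,4,6-trimethoxy-5-(propan-2-yl)-2-(4,4,5,5-tetramethyl-1,3,2-dioxaborolan-2-yl)phenyl]pent-2-enoate | COc1c(OC)c(B2OC(C)(C)C(C)(C)O2)c(c(OC)c1C(C)C)[C@H](O[Si](C)(C)C(C)(C)C)C/C=C(/C)C(=O)OCC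
F4 | step 12 | 4-bromo-2,5-dihydrofuran-2-ol | OC1C=C(Br)CO1
F5 | step 12 | (2E)-2-bromopenta-2,4-dien-1-ol | OC/C(Br)=C\C=C
F6 | step 16 | 11,12,14-trihydroxy-7-oxoabieta-1,8,11,13-tetraen-19,20-olide | Oc1c(O)c2c(c(O)c1C(C)C)C(=O)C[C@@H]1[C@]23C=CC[C@]1(C)C(=O)OC3
F7 | step 16 | 12-hydroxy-7,11,14-trioxoabieta-1,8,12-trien-19,20-olide | OC=4C(=O)C2=C(C(=O)C=4C(C)C)C(=O)C[C@@H]1[C@]23C=CC[C@]1(C)C(=O)OC3
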